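Should the next run of this flask carry more partner than 1.20 equiv? That depends on how strongly the rate of making left-handed product answers to the partner charged, at the point where 20% of both substrates together is converted.

common to all: free catalyst 0.1 mol%

| flask | left-handed substrate | right-handed substrate | partner | impurity | remark |
|---|---|---|---|---|---|
| west | 0.24 M | 0.24 M | 1.2 equiv | 0.38 mM | run made earlier |
| north | 0.98 M | 0.98 M | 1.2 equiv | 0.38 mM | run made earlier |
| south-east | 0.49 M | 0.49 M | 1.2 equiv | 0.76 mM | run made earlier |
| flask | 0.49 M | 0.49 M | 1.20 equiv | 0.38 mM |  |

| run | time / h | left-handed product / % |
|---|---|---|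
| west | 3.00 | 0 |
| west | 6.00 | 0.1 |
| west | 8.00 | 0.3 |
| west | 12.0 | 0.3 |
| west | 15.0 | 0 |
| west | 20.0 | 0.3 |
| north | 3.00 | 11.2 |
| north | 6.00 | 19.5 |
| north | 8.00 | 24.0 |
| north | 12.0 | 31.2 |
| north | 15.0 | 36.0 |
| north | 20.0 | 39.8 |
| south-east | 2.00 | 1.6 |
| south-east | 5.00 | 0.7 |
| south-east | 10.0 | 0.6 |
| south-east | 15.0 | 0 |
| south-east | 20.0 | 0.8 |

(scatter of a reading: 0.5 percentage points)

- apparent order in partner when 20% of the left-handed substrate and right-handed substrate together are converted (percent change of the rate of making left-handed product for one percent more partner charged)

- free catalyst is single-handed; left-handed substrate and right-handed substrate are mirror images of each other, charged as a racemate, each of them at the stated concentration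

By the last reading, west and south-east show hardly any of what north shows, so north is the run I can read. In north, left-handed substrate and partner fall together, so I don't think that curve alone can say which of them the rate follows.

I therefore reckon with what is left. If each product takes one partner, reaching the mark uses 0.196 M in this flask, out of 0.588 M charged, and c(partner) there is 0.392 M. Extra partner doesn't change the amount used up to the mark, so it adds one for one to what is left. I call charged over left the lever: one percent more charged is 1.50 percent more left at the mark. Taking the rate as first order in partner at that moment, which is my assumption, I commit to 1.50 and raise the partner.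

The forecast says 0.1, on the ground that “the rate barely depends on partner”, which differs from my figure.

The flask gives 1.5, the lever of 1.50, not 0.1.

free catalyst + right-handed substrate ⇌ catalyst intermediate B (K = 0.820 M⁻¹, k = 8.64 M⁻¹ min⁻¹); partner + catalyst intermediate B → free catalyst + right-handed product (k = 0.0712 M⁻¹ min⁻¹); partner + catalyst intermediate A → free catalyst + left-handed product (k = 2.57 M⁻¹ min⁻¹); free catalyst + left-handed substrate ⇌ catalyst intermediate A (K = 7.25 M⁻¹, k = 83.2 M⁻¹ min⁻¹); free catalyst + impurity → spent catalyst (k = 720 M⁻¹ min⁻¹) At 10.4 h in this flask, catalyst intermediate A falls back 8.7 times faster than it goes on with partner, which makes going on with partner the rate-limiting step of its round. At the mark, after 35.8 h in this flask, catalyst intermediate A holds 13.1% of the catalyst, more than the 2.67% in catalyst intermediate B. North read 19.5% at 6.00 h, close to the mark, and the lever from that reading is 1.48.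

The earlier runs and the new flask were computed with constants of no real substance, and the scatter is random.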